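**Retrosynthetic overview**
1. Target 30 ⇐ diol 26 by stepwise angeloylation (C6–OH, then the tertiary C11–OH); 26 ⇐ bis-silyl ether 25.
2. 1,10-Oxirane (last ring) ⇐ Shi epoxidation of (Z)-cyclodecene 24; ten-membered carbocycle ⇐ ring-closing metathesis (C1=C10) of lactone diene 23.
3. γ-Lactone ⇐ oxidative lactonisation of 1,4-diol 18; C11 methyl by lactone enolate alkylation; C8–C9 by Keck methallylation of aldehyde 15.
4. C6–C7 ⇐ Fráter–Seebach aldol of hydroxy ester 10 (ketoreductase reduction of keto ester 9) with cis-epoxy aldehyde 7.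
5. 4,5-Oxirane (first ring) ⇐ Sharpless epoxidation of (Z)-dienol 5 ⇐ Negishi coupling of 3 with 4. Ring order: 4,5-oxirane → γ-lactone → carbocycle → 1,10-oxirane.

Assumption: locants C1–C15 in names and comments are the germacrane locants of 30 (C12 lactone carbonyl, C13 methyl on C11, C14 methyl on C10, C15 methyl on C4); "13-nor" marks compounds that lack C13.

**Route**

Step 1
Reactants: 1 but-2-yn-1-ol
Product: 3 (2Z)-3-iodobut-2-en-1-ol, via cyclic sodium alkenylalanate 2 (not isolated)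
Conditions: NaAlH2(OCH2CH2OMe)2 (1.5 equiv), THF, 0 °C; then I2, −78 → 0 °C
Reagents that add atoms: iodine, II
Why: Hydroxyl-directed trans-hydroalumination places aluminium on C3 in a five-membered alanate and iodinolysis with retention gives the (Z)-vinyl iodide (hydroalumination–iodination), fixing the geometry that later becomes the cis 4,5-epoxide.

Step 2
Reactants: 3 (2Z)-3-iodobut-2-en-1-ol; 4 but-3-en-1-ylzinc bromide
Product: 5 (2Z)-3-methylhepta-2,6-dien-1-ol
Conditions: 4 (1.5 equiv), PdCl2(dppf) (5 mol %), THF, 25 °C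
Reagents that add atoms: none
Why: Negishi sp2–sp3 cross-coupling proceeds with retention of the vinyl iodide geometry and tolerates the free hydroxyl, so the chain ends up cis to CH2OH.

Step 3
Reactants: 5 (2Z)-3-methylhepta-2,6-dien-1-ol
Product: 6 [(2S,3R)-3-(but-3-en-1-yl)-3-methyloxiran-2-yl]methanol
Conditions: Ti(OiPr)4 (10 mol %), diethyl L-(+)-tartrate (12 mol %), tBuOOH (2 equiv), 4 Å molecular sieves, CH2Cl2, −20 °C
Reagents that add atoms: tert-butyl hydroperoxide, CC(C)(C)OO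
Why: Catalytic Sharpless asymmetric epoxidation with the L-tartrate delivers oxygen to the allylic alcohol face that gives C5 (S) and C4 (R), the first stereocentres of the route, and leaves the remote terminal alkene alone.

Step 4
Reactants: 6 [(2S,3R)-3-(but-3-en-1-yl)-3-methyloxiran-2-yl]methanol
Product: 7 (2R,3R)-3-(but-3-en-1-yl)-3-methyloxirane-2-carbaldehyde
Conditions: TEMPO (10 mol %), PhI(OAc)2 (1.1 equiv), CH2Cl2, 25 °C
Reagents that add atoms: none
Why: TEMPO/PhI(OAc)2 oxidation stops at the aldehyde under near-neutral conditions, so the cis-epoxy aldehyde forms without epimerisation or ring opening (the descriptor at C5 changes by priority only).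

Step 5
Reactants: 8 ethyl 4-chloro-3-oxobutanoate
Product: 9 ethyl 4-[(4-methoxybenzyl)oxy]-3-oxobutanoate
Conditions: 4-methoxybenzyl alcohol (1.0 equiv), NaH (2.2 equiv), THF, 0 → 25 °C
Reagents that add atoms: 4-methoxybenzyl alcohol, COc1ccc(CO)cc1
Why: Williamson ether synthesis in which the alkoxide displaces the primary chloride while the keto ester is masked as its sodium enolate by the second equivalent of NaH.

Step 6
Reactants: 9 ethyl 4-[(4-methoxybenzyl)oxy]-3-oxobutanoate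
Product: 10 ethyl (3R)-3-hydroxy-4-[(4-methoxybenzyl)oxy]butanoate
Conditions: ketoreductase ((R)-selective, NADPH-dependent), NADP+ (cat.), iPrOH (cosubstrate), phosphate buffer pH 7.0, 30 °C
Reagents that add atoms: none
Why: Enzymatic asymmetric ketone reduction by a ketoreductase delivers hydride from NADPH to one face of the β-keto ester and sets the (R)-carbinol (the C11–O stereocentre), with isopropanol recycling the cofactor.

Step 7
Reactants: 10 ethyl (3R)-3-hydroxy-4-[(4-methoxybenzyl)oxy]butanoate; 7 (2R,3R)-3-(but-3-en-1-yl)-3-methyloxirane-2-carbaldehyde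
Product: 12 ethyl (2R,3R)-2-{(S)-[(2S,3R)-3-(but-3-en-1-yl)-3-methyloxiran-2-yl](hydroxy)methyl}-3-hydroxy-4-[(4-methoxybenzyl)oxy]butanoate, via dilithium alkoxide enolate 11 (not isolated)
Conditions: LiN(iPr)2 (2.2 equiv), THF, −78 → −20 °C; then 7, −78 °C
Reagents that add atoms: none
Why: Fráter–Seebach aldol in which the chelated dianion reacts anti to its carbinol substituent (sets C7 from the enzyme-made centre) and the cis-epoxy aldehyde is attacked under Felkin–Anh control anti to the epoxide C–O bond (sets C6 S); the minor enantiomer of 7 is removed here as a diastereomer.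

Step 8
Reactants: 12 ethyl (2R,3R)-2-{(S)-[(2S,3R)-3-(but-3-en-1-yl)-3-methyloxiran-2-yl](hydroxy)methyl}-3-hydroxy-4-[(4-methoxybenzyl)oxy]butanoate
Product: 13 ethyl (2R,3R)-2-{(S)-[(2S,3R)-3-(but-3-en-1-yl)-3-methyloxiran-2-yl][(triethylsilyl)oxy]methyl}-4-[(4-methoxybenzyl)oxy]-3-[(triethylsilyl)oxy]butanoate
Conditions: Et3SiOTf (2.5 equiv), 2,6-lutidine (4 equiv), CH2Cl2, −78 °C
Reagents that add atoms: triethylsilyl trifluoromethanesulfonate, CC[Si](CC)(CC)OS(=O)(=O)C(F)(F)F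
Why: Silyl ether formation under buffered low-temperature conditions caps both secondary hydroxyls (C6 and C11) before they can open the neighbouring epoxide.

Step 9
Reactants: 13 ethyl (2R,3R)-2-{(S)-[(2S,3R)-3-(but-3-en-1-yl)-3-methyloxiran-2-yl][(triethylsilyl)oxy]methyl}-4-[(4-methoxybenzyl)oxy]-3-[(triethylsilyl)oxy]butanoate
Product: 14 (2R,3R)-2-{(S)-[(2S,3R)-3-(but-3-en-1-yl)-3-methyloxiran-2-yl][(triethylsilyl)oxy]methyl}-4-[(4-methoxybenzyl)oxy]-3-[(triethylsilyl)oxy]butan-1-ol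
Conditions: iBu2AlH (2.5 equiv), CH2Cl2, −78 → −40 °C
Reagents that add atoms: none
Why: Hydride reduction of the ester to the primary alcohol at low temperature leaves the trisubstituted epoxide, the silyl ethers and the benzylic ether untouched.

Step 10
Reactants: 14 (2R,3R)-2-{(S)-[(2S,3R)-3-(but-3-en-1-yl)-3-methyloxiran-2-yl][(triethylsilyl)oxy]methyl}-4-[(4-methoxybenzyl)oxy]-3-[(triethylsilyl)oxy]butan-1-ol
Product: 15 (2R,3R)-2-{(S)-[(2S,3R)-3-(but-3-en-1-yl)-3-methyloxiran-2-yl][(triethylsilyl)oxy]methyl}-4-[(4-methoxybenzyl)oxy]-3-[(triethylsilyl)oxy]butanal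
Conditions: Dess–Martin periodinane (1.3 equiv), pyridine (3 equiv), CH2Cl2, 0 °C
Reagents that add atoms: none
Why: Dess–Martin oxidation under buffered conditions gives the hindered α-branched aldehyde without epimerising C7 or eliminating a β-silyloxy group.

Step 11
Reactants: 15 (2R,3R)-2-{(S)-[(2S,3R)-3-(but-3-en-1-yl)-3-methyloxiran-2-yl][(triethylsilyl)oxy]methyl}-4-[(4-methoxybenzyl)oxy]-3-[(triethylsilyl)oxy]butanal; 16 tributyl(2-methylprop-2-en-1-yl)stannane
Product: 17 (4R,5R,6R)-5-{(S)-[(2S,3R)-3-(but-3-en-1-yl)-3-methyloxiran-2-yl][(triethylsilyl)oxy]methyl}-7-[(4-methoxybenzyl)oxy]-2-methyl-6-[(triethylsilyl)oxy]hept-1-en-4-ol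
Conditions: 16 (2 equiv), (R)-BINOL (20 mol %), Ti(OiPr)4 (10 mol %), 4 Å molecular sieves, CH2Cl2, −20 °C
Reagents that add atoms: none
Why: Keck catalytic asymmetric methallylation, in which the (R)-BINOL/Ti(OiPr)4 catalyst directs the stannane to the Re face of the aldehyde (catalyst control, as the two α-branches are sterically alike) and sets C8 (R).

Step 12
Reactants: 17 (4R,5R,6R)-5-{(S)-[(2S,3R)-3-(but-3-en-1-yl)-3-methyloxiran-2-yl][(triethylsilyl)oxy]methyl}-7-[(4-methoxybenzyl)oxy]-2-methyl-6-[(triethylsilyl)oxy]hept-1-en-4-ol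
Product: 18 (2R,3R,4R)-3-{(S)-[(2S,3R)-3-(but-3-en-1-yl)-3-methyloxiran-2-yl][(triethylsilyl)oxy]methyl}-6-methyl-2-[(triethylsilyl)oxy]hept-6-ene-1,4-diol
Conditions: DDQ (1.3 equiv), CH2Cl2/pH 7 phosphate buffer (10:1), 0 °C
Reagents that add atoms: none
Why: Oxidative cleavage of the 4-methoxybenzyl ether under buffered conditions frees the primary C12 hydroxyl and spares the silyl ethers, the epoxide and both alkenes.

Step 13
Reactants: 18 (2R,3R,4R)-3-{(S)-[(2S,3R)-3-(but-3-en-1-yl)-3-methyloxiran-2-yl][(triethylsilyl)oxy]methyl}-6-methyl-2-[(triethylsilyl)oxy]hept-6-ene-1,4-diol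
Product: 21 (3R,4S,5R)-4-{(S)-[(2S,3R)-3-(but-3-en-1-yl)-3-methyloxiran-2-yl][(triethylsilyl)oxy]methyl}-5-(2-methylprop-2-en-1-yl)-3-[(triethylsilyl)oxy]oxolan-2-one, via hydroxy aldehyde 19 (not isolated), via lactol 20 (not isolated)
Conditions: TEMPO (20 mol %), PhI(OAc)2 (2.5 equiv), CH2Cl2/pH 7 phosphate buffer, 25 °C
Reagents that add atoms: none
Why: TEMPO-mediated oxidative lactonisation oxidises only the primary alcohol, the aldehyde is trapped by the C8 hydroxyl as a lactol and this is oxidised on to the trans-β,γ-disubstituted γ-lactone with no stereocentre touched.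

Step 14
Reactants: 21 (3R,4S,5R)-4-{(S)-[(2S,3R)-3-(but-3-en-1-yl)-3-methyloxiran-2-yl][(triethylsilyl)oxy]methyl}-5-(2-methylprop-2-en-1-yl)-3-[(triethylsilyl)oxy]oxolan-2-one
Product: 23 (3R,4S,5R)-4-{(S)-[(2S,3R)-3-(but-3-en-1-yl)-3-methyloxiran-2-yl][(triethylsilyl)oxy]methyl}-3-methyl-5-(2-methylprop-2-en-1-yl)-3-[(triethylsilyl)oxy]oxolan-2-one, via lithium lactone enolate 22 (not isolated)
Conditions: LiN(iPr)2 (1.3 equiv), THF, −78 °C; MeI (5 equiv), DMPU, −78 → −40 °C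
Reagents that add atoms: iodomethane, CI
Why: Alkylation of the α-silyloxy lactone enolate, where iodomethane enters anti to the bulky β-substituent on C7, so the methyl takes the place of the former hydrogen and C11 (R) is fixed with its oxygen cis to C6.

Step 15
Reactants: 23 (3R,4S,5R)-4-{(S)-[(2S,3R)-3-(but-3-en-1-yl)-3-methyloxiran-2-yl][(triethylsilyl)oxy]methyl}-3-methyl-5-(2-methylprop-2-en-1-yl)-3-[(triethylsilyl)oxy]oxolan-2-one
Product: 24 (1(10)Z,4R,5S,6S,7S,8R,11R)-4,5-epoxy-6,11-bis(triethylsilyloxy)germacr-1(10)-en-12,8-olide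
Conditions: second-generation Grubbs catalyst (10 mol %), toluene (0.002 M), 80 °C
Reagents that add atoms: none
Why: Ring-closing metathesis between the terminal vinyl and the 1,1-disubstituted alkene, preorganised by the trans-lactone and the cis-epoxide, closes the ten-membered ring, and ring strain enforces the (Z)-trisubstituted alkene.

Step 16
Reactants: 24 (1(10)Z,4R,5S,6S,7S,8R,11R)-4,5-epoxy-6,11-bis(triethylsilyloxy)germacr-1(10)-en-12,8-olide
Product: 25 (1R,4R,5S,6S,7S,8R,10S,11R)-1,10:4,5-diepoxy-6,11-bis(triethylsilyloxy)germacran-12,8-olide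
Conditions: D-fructose-derived Shi ketone (30 mol %), KHSO5 (as Oxone, 1.5 equiv), K2CO3, Bu4NHSO4 (cat.), MeCN/CH2(OMe)2/aq. borate buffer pH 10.5, 0 °C
Reagents that add atoms: potassium peroxymonosulfate, [K+].[O-]S(=O)(=O)OO
Why: Shi asymmetric epoxidation under catalyst control, where the chiral dioxirane attacks the cyclic trisubstituted alkene through the spiro transition state on the face it uses for 1-phenylcyclohexene, giving C1 (R) and C10 (S).

Step 17
Reactants: 25 (1R,4R,5S,6S,7S,8R,10S,11R)-1,10:4,5-diepoxy-6,11-bis(triethylsilyloxy)germacran-12,8-olide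
Product: 26 (1R,4R,5S,6S,7R,8R,10S,11R)-1,10:4,5-diepoxy-6,11-dihydroxygermacran-12,8-olide
Conditions: HF·pyridine, pyridine, THF, 0 → 25 °C
Reagents that add atoms: none
Why: Fluoride-mediated desilylation under pyridine-buffered conditions removes both triethylsilyl groups without opening the epoxides or the lactone (the C7 descriptor changes by priority only).

Step 18
Reactants: 26 (1R,4R,5S,6S,7R,8R,10S,11R)-1,10:4,5-diepoxy-6,11-dihydroxygermacran-12,8-olide; 27 angelic acid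
Product: 28 (1R,4R,5S,6S,7S,8R,10S,11R)-6-angeloyloxy-1,10:4,5-diepoxy-11-hydroxygermacran-12,8-olide
Conditions: 27 (4 equiv), 2,4,6-trichlorobenzoyl chloride (4 equiv), Et3N (6 equiv), toluene, 25 °C, filtered; then 26, 75 °C
Reagents that add atoms: none
Why: Yamaguchi-type esterification through the mixed anhydride without a nucleophilic catalyst keeps the (Z)-geometry and acylates the secondary C6 hydroxyl with retention, the tertiary C11 hydroxyl being too hindered to compete.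

Step 19
Reactants: 28 (1R,4R,5S,6S,7S,8R,10S,11R)-6-angeloyloxy-1,10:4,5-diepoxy-11-hydroxygermacran-12,8-olide; 27 angelic acid
Product: 30 (1R,4R,5S,6S,7S,8R,10S,11R)-6,11-bis(angeloyloxy)-1,10:4,5-diepoxygermacran-12,8-olide, via lithium tertiary alkoxide 29 (not isolated)
Conditions: LiN(SiMe3)2 (1.1 equiv), THF, −78 °C; then mixed anhydride from 27 (2 equiv), 2,4,6-trichlorobenzoyl chloride and Et3N, −78 → 0 °C
Reagents that add atoms: none
Why: Alkoxide acylation, in which the lithium alkoxide of the tertiary α-hydroxy lactone attacks the unhindered angeloyl carbonyl of the mixed anhydride at low temperature, so the second angelate is installed without Z→E isomerisation.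

**Compound list**
1 | but-2-yn-1-ol | CC#CCO | starting material
2 | cyclic sodium alkenylalanate from 1 (Al on C3 and on O) | CC1=CCO[Al-]1(OCCOC)OCCOC.[Na+] | intermediate
3 | (2Z)-3-iodobut-2-en-1-ol | C/C(I)=C/CO | intermediate
4 | but-3-en-1-ylzinc bromide | C=CCC[Zn]Br | starting material
5 | (2Z)-3-methylhepta-2,6-dien-1-ol | OC/C=C(C)\CCC=C | intermediate
6 | [(2S,3R)-3-(but-3-en-1-yl)-3-methyloxiran-2-yl]methanol | OC[C@@H]1O[C@]1(C)CCC=C | intermediate
7 | (2R,3R)-3-(but-3-en-1-yl)-3-methyloxirane-2-carbaldehyde | O=C[C@@H]1O[C@]1(C)CCC=C | intermediate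
8 | ethyl 4-chloro-3-oxobutanoate | CCOC(=O)CC(=O)CCl | starting material
9 | ethyl 4-[(4-methoxybenzyl)oxy]-3-oxobutanoate | CCOC(=O)CC(=O)COCc1ccc(OC)cc1 | intermediate
10 | ethyl (3R)-3-hydroxy-4-[(4-methoxybenzyl)oxy]butanoate | CCOC(=O)C[C@@H](O)COCc1ccc(OC)cc1 | intermediate
11 | dilithium alkoxide enolate of 10 | CCOC([O-])=C[C@@H]([O-])COCc1ccc(OC)cc1.[Li+].[Li+] | intermediate
12 | ethyl (2R,3R)-2-{(S)-[(2S,3R)-3-(but-3-en-1-yl)-3-methyloxiran-2-yl](hydroxy)methyl}-3-hydroxy-4-[(4-methoxybenzyl)oxy]butanoate | CCOC(=O)[C@@H]([C@H](O)[C@@H]1O[C@]1(C)CCC=C)[C@@H](O)COCc1ccc(OC)cc1 | intermediate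
13 | bis(triethylsilyl) ether of 12 (2R,3R; carbinol S; oxirane 2S,3R) | CCOC(=O)[C@@H]([C@H](O[Si](CC)(CC)CC)[C@@H]1O[C@]1(C)CCC=C)[C@@H](O[Si](CC)(CC)CC)COCc1ccc(OC)cc1 | intermediate
14 | (2R,3R)-2-{(S)-[(2S,3R)-3-(but-3-en-1-yl)-3-methyloxiran-2-yl][(triethylsilyl)oxy]methyl}-4-[(4-methoxybenzyl)oxy]-3-[(triethylsilyl)oxy]butan-1-ol | OC[C@@H]([C@H](O[Si](CC)(CC)CC)[C@@H]1O[C@]1(C)CCC=C)[C@@H](O[Si](CC)(CC)CC)COCc1ccc(OC)cc1 | intermediate
15 | (2R,3R)-2-{(S)-[(2S,3R)-3-(but-3-en-1-yl)-3-methyloxiran-2-yl][(triethylsilyl)oxy]methyl}-4-[(4-methoxybenzyl)oxy]-3-[(triethylsilyl)oxy]butanal | O=C[C@@H]([C@H](O[Si](CC)(CC)CC)[C@@H]1O[C@]1(C)CCC=C)[C@@H](O[Si](CC)(CC)CC)COCc1ccc(OC)cc1 | intermediate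
16 | tributyl(2-methylprop-2-en-1-yl)stannane | C=C(C)C[Sn](CCCC)(CCCC)CCCC | starting material
17 | (4R,5R,6R)-5-{(S)-[(2S,3R)-3-(but-3-en-1-yl)-3-methyloxiran-2-yl][(triethylsilyl)oxy]methyl}-7-[(4-methoxybenzyl)oxy]-2-methyl-6-[(triethylsilyl)oxy]hept-1-en-4-ol | C=C(C)C[C@@H](O)[C@@H]([C@H](O[Si](CC)(CC)CC)[C@@H]1O[C@]1(C)CCC=C)[C@@H](O[Si](CC)(CC)CC)COCc1ccc(OC)cc1 | intermediate
18 | (2R,3R,4R)-3-{(S)-[(2S,3R)-3-(but-3-en-1-yl)-3-methyloxiran-2-yl][(triethylsilyl)oxy]methyl}-6-methyl-2-[(triethylsilyl)oxy]hept-6-ene-1,4-diol | C=C(C)C[C@@H](O)[C@@H]([C@H](O[Si](CC)(CC)CC)[C@@H]1O[C@]1(C)CCC=C)[C@@H](O[Si](CC)(CC)CC)CO | intermediate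
19 | hydroxy aldehyde from 18 (C12 aldehyde, C8 hydroxyl) | C=C(C)C[C@@H](O)[C@@H]([C@H](O[Si](CC)(CC)CC)[C@@H]1O[C@]1(C)CCC=C)[C@@H](O[Si](CC)(CC)CC)C=O | intermediate
20 | lactol from 19 (both anomers) | C=C(C)C[C@H]1OC(O)[C@H](O[Si](CC)(CC)CC)[C@@H]1[C@H](O[Si](CC)(CC)CC)[C@@H]2O[C@]2(C)CCC=C | intermediate
21 | (3R,4S,5R)-4-{(S)-[(2S,3R)-3-(but-3-en-1-yl)-3-methyloxiran-2-yl][(triethylsilyl)oxy]methyl}-5-(2-methylprop-2-en-1-yl)-3-[(triethylsilyl)oxy]oxolan-2-one | C=C(C)C[C@H]1OC(=O)[C@H](O[Si](CC)(CC)CC)[C@@H]1[C@H](O[Si](CC)(CC)CC)[C@@H]2O[C@]2(C)CCC=C | intermediate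
22 | lithium enolate of lactone 21 | C=C(C)C[C@H]1OC([O-])=C(O[Si](CC)(CC)CC)[C@@H]1[C@H](O[Si](CC)(CC)CC)[C@@H]2O[C@]2(C)CCC=C.[Li+] | intermediate
23 | (3R,4S,5R)-4-{(S)-[(2S,3R)-3-(but-3-en-1-yl)-3-methyloxiran-2-yl][(triethylsilyl)oxy]methyl}-3-methyl-5-(2-methylprop-2-en-1-yl)-3-[(triethylsilyl)oxy]oxolan-2-one | C=C(C)C[C@H]1OC(=O)[C@](C)(O[Si](CC)(CC)CC)[C@@H]1[C@H](O[Si](CC)(CC)CC)[C@@H]2O[C@]2(C)CCC=C | intermediate
24 | (1(10)Z,4R,5S,6S,7S,8R,11R)-4,5-epoxy-6,11-bis(triethylsilyloxy)germacr-1(10)-en-12,8-olide | C/C1=C/CC[C@@]2(C)O[C@H]2[C@@H](O[Si](CC)(CC)CC)[C@H]3[C@@](C)(O[Si](CC)(CC)CC)C(=O)O[C@@H]3C1 | intermediate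
25 | (1R,4R,5S,6S,7S,8R,10S,11R)-1,10:4,5-diepoxy-6,11-bis(triethylsilyloxy)germacran-12,8-olide | C[C@@]12O[C@@H]1CC[C@@]3(C)O[C@H]3[C@@H](O[Si](CC)(CC)CC)[C@H]4[C@@](C)(O[Si](CC)(CC)CC)C(=O)O[C@@H]4C2 | intermediate
26 | (1R,4R,5S,6S,7R,8R,10S,11R)-1,10:4,5-diepoxy-6,11-dihydroxygermacran-12,8-olide | C[C@@]12O[C@@H]1CC[C@@]3(C)O[C@H]3[C@@H](O)[C@H]4[C@@](C)(O)C(=O)O[C@@H]4C2 | intermediate
27 | angelic acid, (2Z)-2-methylbut-2-enoic acid | C/C=C(/C)C(=O)O | starting material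
28 | (1R,4R,5S,6S,7S,8R,10S,11R)-6-angeloyloxy-1,10:4,5-diepoxy-11-hydroxygermacran-12,8-olide | C[C@@]12O[C@@H]1CC[C@@]3(C)O[C@H]3[C@@H](OC(=O)/C(C)=C\C)[C@H]4[C@@](C)(O)C(=O)O[C@@H]4C2 | intermediate
29 | lithium C11 alkoxide of 28 | C[C@@]12O[C@@H]1CC[C@@]3(C)O[C@H]3[C@@H](OC(=O)/C(C)=C\C)[C@H]4[C@@](C)([O-])C(=O)O[C@@H]4C2.[Li+] | intermediate
30 | (1R,4R,5S,6S,7S,8R,10S,11R)-6,11-bis(angeloyloxy)-1,10:4,5-diepoxygermacran-12,8-olide (CNP0219924.2) | C/C=C(/C)C(=O)O[C@H]1[C@@H]2[C@@H](C[C@]3(C)O[C@@H]3CC[C@@]3(C)O[C@@H]13)OC(=O)[C@]2(C)OC(=O)/C(C)=C\C | target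

**Step count and risks**

Total step count: 19. Longest linear sequence: 17 steps (steps 1–4, then 7–19).

Step 15 (ring-closing metathesis to a ten-membered ring with a trisubstituted alkene) is the most likely to fail. The fallback sets out from 17 and comes back at 25, closing the ring before the lactone exists and letting the free C8 hydroxyl direct the second epoxidation. Acyclic hydroxy diene 17 is cyclised with second-generation Grubbs catalyst at high dilution to the macrocyclic homoallylic alcohol F1. VO(acac)2 and tBuOOH with 2,6-lutidine as buffer then deliver oxygen from the vanadate ester of the C8 hydroxyl to the syn face of the (Z)-alkene and give the bis-epoxy alcohol F2. Buffered DDQ removes the 4-methoxybenzyl group to give the bis-epoxy diol F3. TEMPO and PhI(OAc)2 close the bis-epoxy lactone F4, and LiN(iPr)2 with iodomethane methylates C11 anti to the C7–C6 bond to reach 25.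

Step 11 (Keck methallylation of a very hindered, epimerisable aldehyde) may be slow or poorly selective. The fallback sets out from 15 and comes back at 17, replacing the allyl transfer by an organocatalytic aldol. L-Proline (30 mol %) in acetone/DMSO adds the acetone enamine to the Re face of 15 and gives the β-hydroxy methyl ketone F5 with the same C8 configuration. Wittig methylenation of the ketone with Ph3P=CH2 (3 equiv, THF, 0 °C) then gives 17.

Step 19 (acylation of the tertiary α-hydroxy lactone with an isomerisable angeloyl donor) may stall or give tiglate. The fallback sets out from 28 and comes back at 30, building the angelate on the ester oxygen instead of transferring it. Alcohol 28 is acylated with 2-[bis(2,2,2-trifluoroethoxy)phosphoryl]propanoic acid (DCC, DMAP cat., CH2Cl2; a ketene-type acyl donor that reaches hindered alcohols) to give the phosphonopropionate ester F6. Still–Gennari olefination of F6 with acetaldehyde (KN(SiMe3)2, 18-crown-6, THF, −78 °C) then forms the (Z)-2-methylbut-2-enoate, giving 30.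

**Further compounds**
F1 | step 15 | (1(10)Z,4R,5S,6S,7R,8R,11R)-4,5-epoxy-12-(4-methoxybenzyloxy)-6,11-bis(triethylsilyloxy)-13-norgermacr-1(10)-en-8-ol | C/C1=C/CC[C@@]2(C)O[C@H]2[C@@H](O[Si](CC)(CC)CC)[C@@H]([C@@H](O[Si](CC)(CC)CC)COCc2ccc(OC)cc2)[C@H](O)C1
F2 | step 15 | (1R,4R,5S,6S,7R,8R,10S,11R)-1,10:4,5-diepoxy-12-(4-methoxybenzyloxy)-6,11-bis(triethylsilyloxy)-13-norgermacran-8-ol | C[C@@]12O[C@@H]1CC[C@@]3(C)O[C@H]3[C@@H](O[Si](CC)(CC)CC)[C@@H]([C@@H](O[Si](CC)(CC)CC)COCc4ccc(OC)cc4)[C@H](O)C2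
F3 | step 15 | (1R,4R,5S,6S,7R,8R,10S,11R)-1,10:4,5-diepoxy-6,11-bis(triethylsilyloxy)-13-norgermacrane-8,12-diol | C[C@@]12O[C@@H]1CC[C@@]3(C)O[C@H]3[C@@H](O[Si](CC)(CC)CC)[C@@H]([C@@H](O[Si](CC)(CC)CC)CO)[C@H](O)C2
F4 | step 15 | (1R,4R,5S,6S,7S,8R,10S,11R)-1,10:4,5-diepoxy-6,11-bis(triethylsilyloxy)-13-norgermacran-12,8-olide | C[C@@]12O[C@@H]1CC[C@@]3(C)O[C@H]3[C@@H](O[Si](CC)(CC)CC)[C@H]4[C@@H](O[Si](CC)(CC)CC)C(=O)O[C@@H]4C2
F5 | step 11 | (4R,5R,6R)-5-{(S)-[(2S,3R)-3-(but-3-en-1-yl)-3-methyloxiran-2-yl][(triethylsilyl)oxy]methyl}-4-hydroxy-7-[(4-methoxybenzyl)oxy]-6-[(triethylsilyl)oxy]heptan-2-one | CC(=O)C[C@@H](O)[C@@H]([C@H](O[Si](CC)(CC)CC)[C@@H]1O[C@]1(C)CCC=C)[C@@H](O[Si](CC)(CC)CC)COCc1ccc(OC)cc1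
F6 | step 19 | (1R,4R,5S,6S,7S,8R,10S,11R)-6-angeloyloxy-11-{2-[bis(2,2,2-trifluoroethoxy)phosphoryl]propanoyloxy}-1,10:4,5-diepoxygermacran-12,8-olide (both epimers at the phosphonate carbon) | C[C@@]12O[C@@H]1CC[C@@]3(C)O[C@H]3[C@@H](OC(=O)/C(C)=C\C)[C@H]4[C@@](C)(OC(=O)C(C)P(=O)(OCC(F)(F)F)OCC(F)(F)F)C(=O)O[C@@H]4C2
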